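Begin with the easy step: lay the charges side by side and see which is smaller.

| setting | violet | amber | flask |
|---|---|---|---|
| starting material | 1 M | 1 M | 1.0 M |
| second substrate | 1 M | 1.5 M | 1.00 M |
| partner | 1.5 M | 1.5 M | 1.50 M |
| free catalyst | 43 mM | 43 mM | 43 mM |
| temperature | 50 °C | 50 °C | 50 °C |
| remark | the very flask that is asked about, followed so far | run made earlier |  |
| time |  |  | 15 h |
- violet (time / h: target / %): 1.00: 8.1; 2.00: 14.6; 3.00: 17.3; 6.00: 26.5; 12.0: 29.1
- amber (time / min: target / %): 20.0: 2.1; 40.0: 5.2; 50.0: 6.1; 80.0: 6.8; 90.0: 10.3

(scatter of a reading: 1 percentage point)
- Saturday's: at 15 h take out 90% of the target then present, then wait 30 h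
- Friday's: at 15 h raise the temperature by 25 K, then wait 30 h
- Wednesday's: at 15 h add partner, 50.0% of the amount charged, then wait 30 h
- Thursday's: at 15 h add free catalyst, 50.0% of the amount charged, then wait 30 h
- Monday's: change nothing and wait 30 h more
- what is taken out of target is counted as made
- additions bring no volume worth counting
- the earlier runs do not show what temperature does; that part of a forecast is a guess
1. target, in percent of the starting material first charged, at 15 h
2. the option that brings most further target ("none" if no option brings more than 2 percentage points) (Saturday's / Friday's / Wednesday's / Thursday's / Monday's / none)
3. target present, with what was taken out counted in, in percent of the starting material first charged, after Saturday's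
4. target present, with what was taken out counted in, in percent of the starting material first charged, after Wednesday's

Has violet, the asked flask followed so far, stopped? Nearly. It gains 2.6 percentage points between 6.00 h and 12.0 h, with a scatter of 1 point on each reading.

Is the starting material gone? No. At the last reading 70.9% of it has not become target.

So what does second substrate do? Amber holds more of it, yet gains target no faster: 10.3% in 90.0 min, against 14.6% in 2.00 h for violet. My supposition is that second substrate makes no target and takes partner one for one.

What follows? Write the balance of the smaller charge against the larger. Spare partner, c_partner charged minus c_second substrate charged, is what remains for target once second substrate has taken its share: 0.500 M. Violet's last reading sets 0.291 M of target against it, a share of 0.582 reaching target.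

And your numbers? I put the target at 15 h near that last reading, 29.1%. Saturday's adds no partner, so it stays about there. Wednesday's adds 0.750 M of partner. If second substrate has gone by then, the whole addition is spare, which gives 72.8%. Wednesday's is my choice.

Where is this weak? The one-for-one taking is a supposition, the share rests on one reading, and amber's readings end at 90.0 min.

The forecast gave 30.5%, chose Thursday's, and put 32% after Saturday's and 32% after Wednesday's, saying “The zero order in second substrate leans me towards catalyst loss”. We part on the choice of option and on Wednesday's figure, where mine stands above the forecast's; my target at 15 h stands below the forecast's.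

The flask gives 28.5%, and the best option is Wednesday's, bringing 42 points against 0.22 points for Thursday's. Saturday's ends at 28.7% and Wednesday's at 70.4%. At 15.0 h partner, the limiting reagent here, stands at 0.575% of its charge still free. Starting from the computed 28.5%, the spare-partner share gives 72.1% for Wednesday's, against the computed 70.4%.

    starting material + free catalyst ⇌ catalyst intermediate A (K = 1.60 M⁻¹, k = 0.00460 M⁻¹ s⁻¹, Ea = 57.0 kJ mol⁻¹, ΔH = 49.0 kJ mol⁻¹)
    partner → decomposed reagent (k = 1.50 × 10⁻⁵ s⁻¹, Ea = 118 kJ mol⁻¹)
    second substrate + free catalyst ⇌ catalyst intermediate B (K = 170 M⁻¹, k = 0.00680 M⁻¹ s⁻¹, Ea = 65.0 kJ mol⁻¹, ΔH = −26.0 kJ mol⁻¹)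
    partner + catalyst intermediate A → free catalyst + target (k = 0.00130 M⁻¹ s⁻¹, Ea = 56.0 kJ mol⁻¹)
    partner + catalyst intermediate B → free catalyst + second product (k = 0.00400 M⁻¹ s⁻¹, Ea = 68.0 kJ mol⁻¹)
    (constants at 50 °C)

In the neighbour flask with 0.90 M of partner, spare partner is −0.100 M, below zero, so the reckoning has partner going first, second substrate left over and no target from spare partner. Computed, that flask ends with 0.022% of its partner and 27% of its second substrate, so the order holds, but target stands at 10.3%, not zero.

The numbers in the tables were generated by integration from invented constants, and the scatter is random.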